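The five-membered ring (C1 quaternary bridgehead, C2–C3 methylenes, C4 carbinol, C5 bridgehead CH; C6–C10 complete the seven-membered ring, C6 carrying the aroyloxy and C10 the acetoxy group) is disconnected at C1–C2. Taking C4 back to a ketone makes this ring a cyclopentenone, the signature of a Nazarov cyclisation. In one operation the key step closes the five-membered ring onto an intact seven-membered ring, sets quaternary C1 under control of the C10 acetate and leaves a C5=C6 enone through which C6 is oxygenated. Its precursor is the (S)-acetate of 3-acryloyl-2,6-dimethylcyclohepta-2,6-dien-1-ol, reached by one-carbon ring expansion of an iodocyclohexenone.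

Key step: step 9

Remark (numbering and assumptions): C7 is the ring CH2 between C6 and C8, and C8=C9 is the methyl-bearing ring alkene. All numbered starting materials are taken to be commercial. The C10 oxygen is acetylated before the carbonylation because a free hydroxyl would capture the acylpalladium intermediate as a butenolide. The acyl group is attached through a vinyl iodide so that the C8 methyl and the C8=C9 bond can be built without organocopper reagents.

Step 1
Reactants: 1 2-methylcyclohexane-1,3-dione
Product: 2 3-iodo-2-methylcyclohex-2-en-1-one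
Conditions: PPh3, I2, Et3N, MeCN, rt
Reagents that add atoms: iodine, II
Why: Conversion of a cyclic 1,3-dione into its β-iodo enone, in which the enol oxygen is activated as an oxyphosphonium ion and replaced by iodide through addition–elimination; the symmetry of the dione leaves no regiochemical choice.

Step 2
Reactants: 2 3-iodo-2-methylcyclohex-2-en-1-one; 3 iodomethane
Product: 4 rac-3-iodo-2,6-dimethylcyclohex-2-en-1-one
Conditions: LiN(i-Pr)2, THF, −78 °C; MeI, DMPU, −78 → −20 °C
Reagents that add atoms: iodomethane, CI
Why: Kinetic enolate alkylation at the α' carbon of a β-halo enone (cross-conjugated lithium enolate, iodide untouched at low temperature) installs the future C8 methyl; the new stereocentre forms as a racemate and is erased in step 3.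

Step 3
Reactants: 4 rac-3-iodo-2,6-dimethylcyclohex-2-en-1-one
Product: 5 [(4-iodo-1,3-dimethylcyclohexa-1,3-dien-2-yl)oxy]trimethylsilane
Conditions: LiN(i-Pr)2, THF, −78 °C; Me3SiCl, Et3N, −78 → 0 °C
Reagents that add atoms: chlorotrimethylsilane, C[Si](C)(C)Cl
Why: Silyl enol ether formation by kinetic deprotonation of the single α' hydrogen and O-silylation, which gives the tetrasubstituted enol ether regiospecifically.

Step 4
Reactants: 5 [(4-iodo-1,3-dimethylcyclohexa-1,3-dien-2-yl)oxy]trimethylsilane; 6 diiodomethane
Product: 7 rac-[(3-iodo-2,6-dimethylbicyclo[4.1.0]hept-2-en-1-yl)oxy]trimethylsilane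
Conditions: Et2Zn, CH2I2, CH2Cl2, 0 °C → rt
Reagents that add atoms: diiodomethane, ICI
Why: Simmons–Smith cyclopropanation with the electrophilic zinc carbenoid, which should select the electron-rich silyl enol ether alkene over the electron-poor iodoalkene; the two new stereocentres are racemic and are destroyed in step 5.

Step 5
Reactants: 7 rac-[(3-iodo-2,6-dimethylbicyclo[4.1.0]hept-2-en-1-yl)oxy]trimethylsilane
Product: 9 3-iodo-2,6-dimethylcyclohepta-2,6-dien-1-one, via tertiary chloride 8 (not isolated)
Conditions: FeCl3, DMF, 0 °C; then Et3N, CH2Cl2, rt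
Reagents that add atoms: iron trichloride, Cl[Fe](Cl)Cl (supplies only the chlorine of 8, which is lost again on the way to 9)
Why: Oxidative ring expansion of a siloxycyclopropane, in which one-electron oxidation by FeCl3 cleaves the internal cyclopropane bond to a tertiary β-keto radical that is chlorinated, and E1cB loss of HCl then gives the β-methyl cycloheptenone.

Step 6
Reactants: 9 3-iodo-2,6-dimethylcyclohepta-2,6-dien-1-one
Product: 10 (1S)-3-iodo-2,6-dimethylcyclohepta-2,6-dien-1-ol
Conditions: (R)-2-methyl-CBS-oxazaborolidine (20 mol %), catecholborane, toluene, −78 °C; then MeOH, aq. NaHCO3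
Reagents that add atoms: none
Why: Corey–Bakshi–Shibata reduction, in which the ketone binds the oxazaborolidine with its α-methyl-substituted iodoalkenyl arm as the large group and the α-unsubstituted alkenyl arm as the small one, so that the (R)-catalyst should deliver hydride to the face giving the (S)-carbinol at C10, as with 2-substituted cycloalkenones.

Step 7
Reactants: 10 (1S)-3-iodo-2,6-dimethylcyclohepta-2,6-dien-1-ol; 11 acetic anhydride
Product: 12 (1S)-3-iodo-2,6-dimethylcyclohepta-2,6-dien-1-yl acetate
Conditions: Ac2O, pyridine, DMAP (cat.), CH2Cl2, 0 °C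
Reagents that add atoms: acetic anhydride, CC(=O)OC(C)=O
Why: DMAP-catalysed acylation of the secondary allylic alcohol under basic conditions, which leaves C10 untouched and installs the acetate of the target before the carbonylation.

Step 8
Reactants: 12 (1S)-3-iodo-2,6-dimethylcyclohepta-2,6-dien-1-yl acetate; 13 carbon monoxide; 14 tributyl(vinyl)stannane
Product: 15 (1S)-2,6-dimethyl-3-(prop-2-enoyl)cyclohepta-2,6-dien-1-yl acetate
Conditions: Pd(PPh3)4 (5 mol %), CO (1 atm), Bu3SnCH=CH2, THF, 50 °C
Reagents that add atoms: carbon monoxide, [C-]#[O+]; tributyl(vinyl)stannane, C=C[Sn](CCCC)(CCCC)CCCC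
Why: Carbonylative Stille coupling, in which oxidative addition of the vinyl iodide to zerovalent palladium (expected to be much faster than ionisation of the allylic acetate), CO insertion at the hindered alkenylpalladium and vinyl transfer from tin should give the divinyl ketone.

Step 9
Reactants: 15 (1S)-2,6-dimethyl-3-(prop-2-enoyl)cyclohepta-2,6-dien-1-yl acetate
Product: 16 (8S,8aS)-6,8a-dimethyl-3-oxo-1,2,3,5,8,8a-hexahydroazulen-8-yl acetate
Conditions: Sc(OTf)3 (20 mol %), LiClO4 (1 equiv), ClCH2CH2Cl, 50 °C
Reagents that add atoms: none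
Why: Binding of Sc(OTf)3 to the C4 carbonyl generates the hydroxypentadienyl cation C2=C3–C4–C5=C1, which closes to form C1–C2; the oxyallyl cation then loses a proton from C6 (C1 is quaternary and C5=C6 is the more substituted alkene) and the scandium dienolate is protonated at C3 to give the C5=C6 enone. This is the Lewis-acid-catalysed Nazarov cyclisation of a cycloalkenyl vinyl ketone, a known way to build a methyl-bearing ring-fusion carbon. The one ring formed, the cyclopentenone, closes by thermal 4π conrotatory electrocyclisation of the pentadienyl cation. The one new stereocentre, quaternary C1, is controlled by the adjacent C10 stereocentre: A(1,2) strain with the C1 methyl holds the C10 acetoxy group pseudoaxial, so C2 should bond to the face of C1 anti to it, leaving methyl and acetoxy cis. The step needs torquoselectivity, proton loss toward C6 and survival of the allylic acetate; these rest on the allylic stereocentre, the blocked C1 and the use of a mild oxophilic catalyst.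

Step 10
Reactants: 16 (8S,8aS)-6,8a-dimethyl-3-oxo-1,2,3,5,8,8a-hexahydroazulen-8-yl acetate
Product: 18 (3aS,4S,8S,8aS)-4-hydroxy-6,8a-dimethyl-3-oxo-1,2,3,3a,4,5,8,8a-octahydroazulen-8-yl acetate, via C6 pinacol boronate 17 (not isolated)
Conditions: CuCl (10 mol %), Xantphos (10 mol %), NaOt-Bu (20 mol %), B2pin2, MeOH (2 equiv), THF, rt; then NaBO3·4H2O, THF–H2O, rt
Reagents that add atoms: bis(pinacolato)diboron, CC1(C)OB(OC1(C)C)B1OC(C)(C)C(C)(C)O1 (boryl group of 17); NaBO3 (sodium perborate), [Na+].[O-]OB=O (the C6 oxygen of 18)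
Why: Copper-catalysed conjugate borylation followed by stereoretentive perborate oxidation of the C–B bond; the boryl–copper species should add to C6 from the face anti to the C1 methyl, and C5, protonated by MeOH and epimerisable under the alkoxide, should settle as the trans-fused ketone, in which C4, the C6 substituent and the C10 acetate are all equatorial on the seven-membered ring.

Step 11
Reactants: 18 (3aS,4S,8S,8aS)-4-hydroxy-6,8a-dimethyl-3-oxo-1,2,3,3a,4,5,8,8a-octahydroazulen-8-yl acetate; 19 isopropylmagnesium chloride
Product: 20 (3R,3aS,4S,8S,8aS)-3,4-dihydroxy-6,8a-dimethyl-3-(propan-2-yl)-1,2,3,3a,4,5,8,8a-octahydroazulen-8-yl acetate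
Conditions: i-PrMgCl (4 equiv), CeCl3 (anhydrous), THF, −78 °C; aq. NH4Cl
Reagents that add atoms: isopropylmagnesium chloride, CC(C)[Mg]Cl
Why: Organocerium addition to a ketone, in which the weakly basic, oxophilic isopropylcerium reagent should add to C4 faster than it enolises the ketone or attacks the acetate, approaching from the face of H5 anti to the C1 methyl so that the new hydroxyl is cis to that methyl.

Step 12
Reactants: 20 (3R,3aS,4S,8S,8aS)-3,4-dihydroxy-6,8a-dimethyl-3-(propan-2-yl)-1,2,3,3a,4,5,8,8a-octahydroazulen-8-yl acetate; 21 4-methoxybenzoyl chloride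
Product: 22 (3R,3aS,4S,8S,8aS)-8-(acetyloxy)-3-hydroxy-6,8a-dimethyl-3-(propan-2-yl)-1,2,3,3a,4,5,8,8a-octahydroazulen-4-yl 4-methoxybenzoate
Conditions: 4-MeOC6H4COCl, Et3N, DMAP, CH2Cl2, 0 °C → rt
Reagents that add atoms: 4-methoxybenzoyl chloride, COc1ccc(C(Cl)=O)cc1
Why: DMAP-catalysed acylation, selective for the secondary C6 hydroxyl because the tertiary C4 hydroxyl is inert under these conditions; no stereocentre is touched.

Compound list
1 | 2-methylcyclohexane-1,3-dione | CC1C(=O)CCCC1=O | starting material
2 | 3-iodo-2-methylcyclohex-2-en-1-one | CC1=C(I)CCCC1=O | intermediate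
3 | iodomethane | CI | starting material
4 | rac-3-iodo-2,6-dimethylcyclohex-2-en-1-one | CC1=C(I)CCC(C)C1=O | intermediate
5 | [(4-iodo-1,3-dimethylcyclohexa-1,3-dien-2-yl)oxy]trimethylsilane | CC1=C(O[Si](C)(C)C)C(C)=C(I)CC1 | intermediate
6 | diiodomethane | ICI | starting material
7 | rac-[(3-iodo-2,6-dimethylbicyclo[4.1.0]hept-2-en-1-yl)oxy]trimethylsilane (cis-fused cyclopropane) | C[Si](C)(C)OC12CC1(C)CCC(I)=C2C | intermediate
8 | rac-6-chloro-3-iodo-2,6-dimethylcyclohept-2-en-1-one (formed in the flask, not isolated) | CC1(Cl)CCC(I)=C(C)C(=O)C1 | intermediate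
9 | 3-iodo-2,6-dimethylcyclohepta-2,6-dien-1-one | CC1=CC(=O)C(C)=C(I)CC1 | intermediate
10 | (1S)-3-iodo-2,6-dimethylcyclohepta-2,6-dien-1-ol | IC1=C(C)[C@@H](O)C=C(C)CC1 | intermediate
11 | acetic anhydride | CC(=O)OC(C)=O | starting material
12 | (1S)-3-iodo-2,6-dimethylcyclohepta-2,6-dien-1-yl acetate | IC1=C(C)[C@@H](OC(C)=O)C=C(C)CC1 | intermediate
13 | carbon monoxide | [C-]#[O+] | starting material
14 | tributyl(vinyl)stannane | C=C[Sn](CCCC)(CCCC)CCCC | starting material
15 | (1S)-2,6-dimethyl-3-(prop-2-enoyl)cyclohepta-2,6-dien-1-yl acetate (Nazarov precursor) | C=CC(=O)C1=C(C)[C@@H](OC(C)=O)C=C(C)CC1 | intermediate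
16 | (8S,8aS)-6,8a-dimethyl-3-oxo-1,2,3,5,8,8a-hexahydroazulen-8-yl acetate (C5=C6 enone, methyl and acetoxy cis) | O=C1CC[C@]2(C)[C@@H](OC(C)=O)C=C(C)CC=C12 | intermediate
17 | (3aR,4S,8S,8aS)-6,8a-dimethyl-3-oxo-4-(4,4,5,5-tetramethyl-1,3,2-dioxaborolan-2-yl)-1,2,3,3a,4,5,8,8a-octahydroazulen-8-yl acetate (trans-fused, boryl group anti to the C1 methyl; formed in the flask, not isolated) | CC1(C)OB(OC1(C)C)[C@H]2CC(C)=C[C@H](OC(C)=O)[C@@]3(C)CCC(=O)[C@H]23 | intermediate
18 | (3aS,4S,8S,8aS)-4-hydroxy-6,8a-dimethyl-3-oxo-1,2,3,3a,4,5,8,8a-octahydroazulen-8-yl acetate (trans-fused, C6 hydroxyl and H5 anti to the C1 methyl) | O[C@H]2CC(C)=C[C@H](OC(C)=O)[C@@]3(C)CCC(=O)[C@H]23 | intermediate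
19 | isopropylmagnesium chloride | CC(C)[Mg]Cl | starting material
20 | (3R,3aS,4S,8S,8aS)-3,4-dihydroxy-6,8a-dimethyl-3-(propan-2-yl)-1,2,3,3a,4,5,8,8a-octahydroazulen-8-yl acetate | O[C@H]2CC(C)=C[C@H](OC(C)=O)[C@@]3(C)CC[C@@](O)(C(C)C)[C@H]23 | intermediate
21 | 4-methoxybenzoyl chloride | COc1ccc(C(Cl)=O)cc1 | starting material
22 | (3R,3aS,4S,8S,8aS)-8-(acetyloxy)-3-hydroxy-6,8a-dimethyl-3-(propan-2-yl)-1,2,3,3a,4,5,8,8a-octahydroazulen-4-yl 4-methoxybenzoate (CNP0256979.3) | COc1ccc(C(=O)O[C@H]2CC(C)=C[C@H](OC(C)=O)[C@@]3(C)CC[C@@](O)(C(C)C)[C@H]23)cc1 | target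

Total step count: 12. Longest linear sequence: 12 steps (1 → 22).

Steps most likely to fail

Step 9 (Nazarov cyclisation). The unpolarised pentadienyl cation may close slowly. That would give time for Lewis-acid ionisation of the allylic C10 acetate, for sequestration of the catalyst by the ester carbonyl, or for migration of the C8=C9 bond into conjugation. The conrotation may also show incomplete torquoselectivity. The fallback changes the C10 spectator group; it sets out from alcohol 10 and rejoins the route at 16. Silylation of 10 (t-BuMe2SiCl, imidazole, DMF) should give the silyl ether F1. Carbonylative Stille coupling as in step 8 should give the silyloxy divinyl ketone F2. With no acyloxy leaving group or chelating ester present, and with a bulkier pseudoaxial group to sharpen the facial bias at C1, a stoichiometric promoter at low temperature (BF3·OEt2, CH2Cl2, −40 °C) can be used for the cyclisation to the silyloxy enone F3. HF·pyridine (THF, 0 °C) should release the hydroxy enone F4, and acetylation (Ac2O, pyridine, DMAP) gives 16.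

Step 10 (conjugate borylation and oxidation). The boryl–copper species may add to C6 with poor facial selectivity or attack the allylic acetate in an SN2' sense. Protonation at C5 may also deliver the cis ring fusion without equilibrating. The fallback brings in the C6 oxygen as an epoxide; it sets out from 16 and rejoins at 18. Nucleophilic epoxidation (t-BuOOH, DBU, CH2Cl2, 0 °C) should add the hydroperoxide to C6 anti to the C1 methyl and close onto C5 on the same face, giving the epoxy ketone F5. Reductive opening of the α-carbon–oxygen bond with SmI2 (THF, MeOH, −78 °C) should then give 18, with C5 protonated at low temperature from the samarium enolate.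

Step 11 (isopropyl addition). The branched organometallic may enolise the ketone or reduce it by β-hydride transfer, attack the acetate, or add from the wrong face. The fallback uses an sp2 nucleophile that cannot donate hydride; it sets out from 18 and rejoins at 20. Addition of CH2=C(CH3)MgBr with CeCl3 (THF, −78 °C) should give the isopropenyl carbinol F6. Hydrogenation with H2 and RhCl(PPh3)3 (benzene, rt) should then saturate the 1,1-disubstituted alkene and leave the trisubstituted C8=C9 bond untouched, giving 20.

Further compounds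
F1 | step 9 | tert-butyl{[(1S)-3-iodo-2,6-dimethylcyclohepta-2,6-dien-1-yl]oxy}dimethylsilane | IC1=C(C)[C@@H](O[Si](C)(C)C(C)(C)C)C=C(C)CC1
F2 | step 9 | 1-[(3S)-3-{[tert-butyl(dimethyl)silyl]oxy}-2,5-dimethylcyclohepta-1,4-dien-1-yl]prop-2-en-1-one | C=CC(=O)C1=C(C)[C@@H](O[Si](C)(C)C(C)(C)C)C=C(C)CC1
F3 | step 9 | (8S,8aS)-8-{[tert-butyl(dimethyl)silyl]oxy}-6,8a-dimethyl-1,2,8,8a-tetrahydroazulen-3(5H)-one | O=C1CC[C@]2(C)[C@@H](O[Si](C)(C)C(C)(C)C)C=C(C)CC=C12
F4 | step 9 | (8S,8aS)-8-hydroxy-6,8a-dimethyl-1,2,8,8a-tetrahydroazulen-3(5H)-one | O=C1CC[C@]2(C)[C@@H](O)C=C(C)CC=C12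
F5 | step 10 | C5–C6 epoxide of 16, epoxide oxygen anti to the C1 methyl | O1[C@H]2CC(C)=C[C@H](OC(C)=O)[C@@]3(C)CCC(=O)[C@]123
F6 | step 11 | isopropenyl analogue of 20 (prop-1-en-2-yl in place of propan-2-yl at C4) | O[C@H]2CC(C)=C[C@H](OC(C)=O)[C@@]3(C)CC[C@@](O)(C(C)=C)[C@H]23
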